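The benzenoid ring of the isoquinoline (C4a, C5, C6, C7, C8, C8a) is fused to the nitrogen ring through C4a–C8a and carries C7–H beside C8–OMe, the imprint of an alcohol adding across a C7–C8 aryne. Both rings are therefore opened at C4a–C8a and C5–C6 to a triyne: an N-tosyl (S,S)-amine with a bromobutadiynyl arm on the future C1 and a naphthyl-capped propargyl arm on the future C3. One thermal cascade should close both rings, bring in the biaryl bond as a ready-made alkyne–naphthyl bond and place C8–OMe by methanol capture; the C6 bromine steers that addition and is later exchanged for the second methoxy group.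

Key step: step 10

Remark: the target SMILES leaves the hindered C5–C1' biaryl axis undefined, so the route fixes only C1 and C3 (both S); both rotamers about that axis are expected from step 10 and can be separated by chromatography at 21 or 22 if one is wanted.

Step 1
Reactants: 1 N,N-diethyl-2-methoxybenzamide; 2 3-bromo-2-methylprop-1-ene
Product: 5 N,N-diethyl-2-methoxy-6-(2-methylprop-2-en-1-yl)benzamide, via aryllithium 3 (not isolated), via arylmagnesium bromide 4 (not isolated)
Conditions: s-BuLi, TMEDA, THF, −78 °C; MgBr2·OEt2; 2, −78 °C to rt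
Reagents that add atoms: none
Why: Directed ortho-metalation by the tertiary amide places lithium at C6, and transmetalation to the arylmagnesium bromide allows clean allylation with the methallyl bromide, which the more basic aryllithium would partly deprotonate or exchange.

Step 2
Reactants: 5 N,N-diethyl-2-methoxy-6-(2-methylprop-2-en-1-yl)benzamide
Product: 6 8-methoxy-3-methylnaphthalen-1-ol
Conditions: LiN(iPr)2, THF, −78 °C to rt; aq. HCl
Reagents that add atoms: none
Why: Anionic ring annulation of an ortho-allylbenzamide: deprotonation at the benzylic–allylic CH2 gives an allyl anion whose far carbon attacks the adjacent amide carbonyl, and loss of diethylamide followed by enolisation gives the 1-naphthol.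

Step 3
Reactants: 6 8-methoxy-3-methylnaphthalen-1-ol
Product: 7 1,8-dimethoxy-3-methylnaphthalene
Conditions: NaH, MeI, DMF, 0 °C to rt
Reagents that add atoms: iodomethane, CI
Why: Williamson ether synthesis on the sodium naphtholate, with NaH in DMF chosen to break the peri hydrogen bond between the hydroxyl and the C8 methoxy group.

Step 4
Reactants: 7 1,8-dimethoxy-3-methylnaphthalene
Product: 8 1-iodo-4,5-dimethoxy-2-methylnaphthalene
Conditions: NIS, MeCN, 0 °C to rt, dark
Reagents that add atoms: N-iodosuccinimide, O=C1CCC(=O)N1I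
Why: Electrophilic aromatic iodination should take place at C4 of 7, which is para to the C1 methoxy group and ortho to the methyl group and is the site at which this ring system brominates; the iodide is preferred to the bromide so that oxidative addition at this hindered, electron-rich carbon is easy in step 6.

Step 5
Reactants: 9 (S)-2-methyl-1-(4-methylbenzenesulfonyl)aziridine; 10 lithium acetylide–ethylenediamine complex
Product: 11 N-[(2S)-pent-4-yn-2-yl]-4-methylbenzenesulfonamide
Conditions: DMSO, rt; H2O
Reagents that add atoms: none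
Why: SN2 ring opening of the sulfonyl-activated aziridine by the acetylide at the unsubstituted CH2 leaves the methyl-bearing stereocentre (future C3, S) untouched and gives the terminal alkyne without a protecting group.

Step 6
Reactants: 11 N-[(2S)-pent-4-yn-2-yl]-4-methylbenzenesulfonamide; 8 1-iodo-4,5-dimethoxy-2-methylnaphthalene
Product: 12 N-[(2S)-5-(4,5-dimethoxy-2-methylnaphthalen-1-yl)pent-4-yn-2-yl]-4-methylbenzenesulfonamide
Conditions: Pd(PPh3)2Cl2 (cat.), CuI (cat.), Et3N, THF, 50 °C
Reagents that add atoms: none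
Why: Sonogashira coupling, in which zerovalent palladium inserts into the aryl C–I bond and the copper acetylide of the only terminal alkyne present transfers the alkynyl group; the sulfonamide N–H is tolerated.

Step 7
Reactants: 12 N-[(2S)-5-(4,5-dimethoxy-2-methylnaphthalen-1-yl)pent-4-yn-2-yl]-4-methylbenzenesulfonamide; 13 (R)-but-3-yn-2-ol
Product: 14 N-[(2S)-but-3-yn-2-yl]-N-[(2S)-5-(4,5-dimethoxy-2-methylnaphthalen-1-yl)pent-4-yn-2-yl]-4-methylbenzenesulfonamide
Conditions: PBu3, TMAD, toluene, 0 °C to 60 °C
Reagents that add atoms: none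
Why: Mitsunobu N-alkylation, in which the sulfonamide anion displaces the alkoxyphosphonium ion of the small, activated propargylic carbinol by SN2 with inversion, so that the (R)-alcohol gives the (S)-configured C–N centre (future C1); PBu3 and TMAD are used because an N-sec-alkyl tosylamide is a weakly acidic and hindered pronucleophile.

Step 8
Reactants: 14 N-[(2S)-but-3-yn-2-yl]-N-[(2S)-5-(4,5-dimethoxy-2-methylnaphthalen-1-yl)pent-4-yn-2-yl]-4-methylbenzenesulfonamide; 15 (bromoethynyl)tri(propan-2-yl)silane
Product: 16 N-[(2S)-5-(4,5-dimethoxy-2-methylnaphthalen-1-yl)pent-4-yn-2-yl]-4-methyl-N-[(2S)-6-[tri(propan-2-yl)silyl]hexa-3,5-diyn-2-yl]benzenesulfonamide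
Conditions: CuCl (cat.), NH2OH·HCl, n-BuNH2, H2O/CH2Cl2, 0 °C
Reagents that add atoms: none
Why: Cadiot–Chodkiewicz coupling of the copper acetylide from 14 with the bromoalkyne gives the unsymmetrical 1,3-diyne, and the bulky silyl cap withstands the amine base.

Step 9
Reactants: 16 N-[(2S)-5-(4,5-dimethoxy-2-methylnaphthalen-1-yl)pent-4-yn-2-yl]-4-methyl-N-[(2S)-6-[tri(propan-2-yl)silyl]hexa-3,5-diyn-2-yl]benzenesulfonamide
Product: 18 N-[(2S)-6-bromohexa-3,5-diyn-2-yl]-N-[(2S)-5-(4,5-dimethoxy-2-methylnaphthalen-1-yl)pent-4-yn-2-yl]-4-methylbenzenesulfonamide, via silver diynide 17 (not isolated)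
Conditions: AgF, MeCN, rt, dark; NBS, 0 °C; aq. NH4Cl
Reagents that add atoms: N-bromosuccinimide, O=C1CCC(=O)N1Br
Why: Fluoride-driven desilylation by AgF gives the silver diynide, which NBS brominates at carbon far faster than it attacks an arene, so that adding NBS only after the acetylide has formed and keeping it cold should spare the electron-rich naphthalene.

Step 10
Reactants: 18 N-[(2S)-6-bromohexa-3,5-diyn-2-yl]-N-[(2S)-5-(4,5-dimethoxy-2-methylnaphthalen-1-yl)pent-4-yn-2-yl]-4-methylbenzenesulfonamide; 19 methanol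
Product: 21 (1S,3S)-6-bromo-5-(4,5-dimethoxy-2-methylnaphthalen-1-yl)-8-methoxy-1,3-dimethyl-2-(4-methylbenzenesulfonyl)-1,2,3,4-tetrahydroisoquinoline, via C7–C8 aryne 20 (not isolated)
Conditions: MeOH/PhCl (1:4), 0.005 M, sealed tube, 120 °C, dark
Reagents that add atoms: none
Why: Proposed new method: heating should join the 1,3-diyne (future C8a, C8, C7, C6) and the naphthyl alkyne (future C4a, C5) in a net [4+2] cycloaddition, concerted or through a diradical that first links C8a to C4a, to give the C7–C8 aryne 20, which methanol captures by O–C8 bonding and proton delivery to C7; the closest known reaction type is the thermal hexadehydro-Diels–Alder cyclisation of sulfonamide-tethered triynes with three-atom tethers followed by alcohol trapping, whereas a four-atom tether, a bromodiyne and a 2-methylnaphthyl alkyne have not been shown together. The nitrogen ring closes in 6-exo-dig fashion with respect to both alkynes when C8a–C4a forms, and the benzenoid ring closes through the second cycloaddition bond C5–C6. No stereocentre is created: C1 and C3 are carried through unchanged, and the C5–C1' axis arises without control. The step needs methanol to add at C8 and not at C7, which the inductively withdrawing C6 bromine should secure by polarising the aryne so that the developing negative charge sits on C7 next to it, as in 3-halobenzynes. Folding of the tether is helped by the N-sulfonyl group and the two methyl-bearing carbons, and high dilution in a methanol-rich medium should suppress intermolecular aryne reactions and hydrogen-transfer reduction.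

Step 11
Reactants: 21 (1S,3S)-6-bromo-5-(4,5-dimethoxy-2-methylnaphthalen-1-yl)-8-methoxy-1,3-dimethyl-2-(4-methylbenzenesulfonyl)-1,2,3,4-tetrahydroisoquinoline
Product: 22 (1S,3S)-5-(4,5-dimethoxy-2-methylnaphthalen-1-yl)-6,8-dimethoxy-1,3-dimethyl-2-(4-methylbenzenesulfonyl)-1,2,3,4-tetrahydroisoquinoline
Conditions: CuI, NaOMe, MeOH/DMF, 110 °C
Reagents that add atoms: sodium methoxide, C[O-].[Na+]
Why: Ullmann-type methoxylation, in which a methoxide complex of monovalent copper adds oxidatively to the C6–Br bond and forms the C6–O bond by reductive elimination; the tertiary sulfonamide and both stereocentres are inert to methoxide.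

Step 12
Reactants: 22 (1S,3S)-5-(4,5-dimethoxy-2-methylnaphthalen-1-yl)-6,8-dimethoxy-1,3-dimethyl-2-(4-methylbenzenesulfonyl)-1,2,3,4-tetrahydroisoquinoline
Product: 23 (1S,3S)-5-(4,5-dimethoxy-2-methylnaphthalen-1-yl)-6,8-dimethoxy-1,3-dimethyl-1,2,3,4-tetrahydroisoquinoline
Conditions: NaC10H8 (sodium naphthalenide), DME, −78 °C; aq. NH4Cl
Reagents that add atoms: none
Why: Reductive desulfonylation by single-electron transfer from the naphthalene radical anion to the tosyl group cleaves the S–N bond at −78 °C, where the aryl methyl ethers, the electron-rich naphthalene and the benzylic C1–N bond should survive and neither C1 nor C3 can epimerise.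

Compound list

1 | N,N-diethyl-2-methoxybenzamide | CCN(CC)C(=O)c1ccccc1OC | starting material
2 | 3-bromo-2-methylprop-1-ene | C=C(C)CBr | starting material
3 | [2-(diethylcarbamoyl)-3-methoxyphenyl]lithium | CCN(CC)C(=O)c1c([Li])cccc1OC | intermediate (not isolated)
4 | [2-(diethylcarbamoyl)-3-methoxyphenyl]magnesium bromide | CCN(CC)C(=O)c1c([Mg]Br)cccc1OC | intermediate (not isolated)
5 | N,N-diethyl-2-methoxy-6-(2-methylprop-2-en-1-yl)benzamide | CCN(CC)C(=O)c1c(CC(C)=C)cccc1OC | intermediate
6 | 8-methoxy-3-methylnaphthalen-1-ol | COc1cccc2cc(C)cc(O)c12 | intermediate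
7 | 1,8-dimethoxy-3-methylnaphthalene | COc1cc(C)cc2cccc(OC)c12 | intermediate
8 | 1-iodo-4,5-dimethoxy-2-methylnaphthalene | COc1cc(C)c(I)c2cccc(OC)c12 | intermediate
9 | (S)-2-methyl-1-(4-methylbenzenesulfonyl)aziridine | C[C@H]1CN1S(=O)(=O)c1ccc(C)cc1 | starting material
10 | lithium acetylide–ethylenediamine complex | [Li]C#C.NCCN | starting material
11 | N-[(2S)-pent-4-yn-2-yl]-4-methylbenzenesulfonamide | C#CC[C@H](C)NS(=O)(=O)c1ccc(C)cc1 | intermediate
12 | N-[(2S)-5-(4,5-dimethoxy-2-methylnaphthalen-1-yl)pent-4-yn-2-yl]-4-methylbenzenesulfonamide | COc1cc(C)c(C#CC[C@H](C)NS(=O)(=O)c3ccc(C)cc3)c2cccc(OC)c12 | intermediate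
13 | (R)-but-3-yn-2-ol | C[C@@H](O)C#C | starting material
14 | N-[(2S)-but-3-yn-2-yl]-N-[(2S)-5-(4,5-dimethoxy-2-methylnaphthalen-1-yl)pent-4-yn-2-yl]-4-methylbenzenesulfonamide | C#C[C@H](C)N(S(=O)(=O)c1ccc(C)cc1)[C@@H](C)CC#Cc1c(C)cc(OC)c2c(OC)cccc12 | intermediate
15 | (bromoethynyl)tri(propan-2-yl)silane | CC(C)[Si](C#CBr)(C(C)C)C(C)C | starting material
16 | N-[(2S)-5-(4,5-dimethoxy-2-methylnaphthalen-1-yl)pent-4-yn-2-yl]-4-methyl-N-[(2S)-6-[tri(propan-2-yl)silyl]hexa-3,5-diyn-2-yl]benzenesulfonamide | CC(C)[Si](C#CC#C[C@H](C)N(S(=O)(=O)c1ccc(C)cc1)[C@@H](C)CC#Cc1c(C)cc(OC)c2c(OC)cccc12)(C(C)C)C(C)C | intermediate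
17 | silver acetylide of N-[(2S)-hexa-3,5-diyn-2-yl]-N-[(2S)-5-(4,5-dimethoxy-2-methylnaphthalen-1-yl)pent-4-yn-2-yl]-4-methylbenzenesulfonamide (silver on the terminal diyne carbon) | [Ag]C#CC#C[C@H](C)N(S(=O)(=O)c1ccc(C)cc1)[C@@H](C)CC#Cc1c(C)cc(OC)c2c(OC)cccc12 | intermediate (not isolated)
18 | N-[(2S)-6-bromohexa-3,5-diyn-2-yl]-N-[(2S)-5-(4,5-dimethoxy-2-methylnaphthalen-1-yl)pent-4-yn-2-yl]-4-methylbenzenesulfonamide | BrC#CC#C[C@H](C)N(S(=O)(=O)c1ccc(C)cc1)[C@@H](C)CC#Cc1c(C)cc(OC)c2c(OC)cccc12 | intermediate
19 | methanol | CO | starting material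
20 | (1S,3S)-6-bromo-5-(4,5-dimethoxy-2-methylnaphthalen-1-yl)-1,3-dimethyl-2-(4-methylbenzenesulfonyl)-7,8-didehydro-1,2,3,4-tetrahydroisoquinoline (C7–C8 aryne) | BrC1=C(c2c(C)cc(OC)c3c(OC)cccc23)C2=C(C#C1)[C@H](C)N(S(=O)(=O)c1ccc(C)cc1)[C@@H](C)C2 | intermediate (not isolated)
21 | (1S,3S)-6-bromo-5-(4,5-dimethoxy-2-methylnaphthalen-1-yl)-8-methoxy-1,3-dimethyl-2-(4-methylbenzenesulfonyl)-1,2,3,4-tetrahydroisoquinoline | Brc1cc(OC)c2c(c1-c1c(C)cc(OC)c3c(OC)cccc13)C[C@H](C)N(S(=O)(=O)c1ccc(C)cc1)[C@H]2C | intermediate
22 | (1S,3S)-5-(4,5-dimethoxy-2-methylnaphthalen-1-yl)-6,8-dimethoxy-1,3-dimethyl-2-(4-methylbenzenesulfonyl)-1,2,3,4-tetrahydroisoquinoline | COc1cc(OC)c2c(c1-c1c(C)cc(OC)c3c(OC)cccc13)C[C@H](C)N(S(=O)(=O)c1ccc(C)cc1)[C@H]2C | intermediate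
23 | (1S,3S)-5-(4,5-dimethoxy-2-methylnaphthalen-1-yl)-6,8-dimethoxy-1,3-dimethyl-1,2,3,4-tetrahydroisoquinoline | COc1cc(OC)c2c(c1-c1c(C)cc(OC)c3c(OC)cccc13)C[C@H](C)N[C@H]2C | target

Total step count: 12. Longest linear sequence: 11 steps (1 → 5 → 6 → 7 → 8 → 12 → 14 → 16 → 18 → 21 → 22 → 23); the amine branch from 9 joins at step 6.

Steps most likely to fail

1. Step 10, the triyne cascade. The cycloaddition may be too slow at temperatures that the bromodiyne tolerates, so that polymerisation or loss of bromine outruns ring closure, or methanol may add in the wrong sense or reduce the aryne. The fallback uses the established biaryl-coupling logic; it sets out from 9 and 8 and comes back to the route at 22. Copper-catalysed opening of aziridine 9 with 3,5-dimethoxyphenylmagnesium bromide (CuI cat., THF, −30 °C to rt) should give N-[(2S)-1-(3,5-dimethoxyphenyl)propan-2-yl]-4-methylbenzenesulfonamide F1. An N-sulfonyl Pictet–Spengler reaction of F1 with acetaldehyde diethyl acetal and BF3·OEt2 in CH2Cl2 should close the nitrogen ring onto the activated arene and give (1S,3S)-6,8-dimethoxy-1,3-dimethyl-2-(4-methylbenzenesulfonyl)-1,2,3,4-tetrahydroisoquinoline F2. The 1,3-trans isomer is expected, because the cis isomer would need either a syn-diaxial pair of methyl groups or two allylic-strain contacts with the sulfonyl group; any cis isomer would be removed by crystallisation. NBS in MeCN at 0 °C should brominate F2 at C5, para to the C8 methoxy group, to give (1S,3S)-5-bromo-6,8-dimethoxy-1,3-dimethyl-2-(4-methylbenzenesulfonyl)-1,2,3,4-tetrahydroisoquinoline F3. Iodine–lithium exchange on 8 (n-BuLi, THF, −78 °C), B(OMe)3 and acidic work-up should give (4,5-dimethoxy-2-methylnaphthalen-1-yl)boronic acid F4. Suzuki–Miyaura coupling of F3 with F4 (Pd(OAc)2, SPhos, K3PO4, toluene/water, 100 °C) should then give 22 as the same pair of rotamers, and step 12 follows as written.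

2. Step 7, the Mitsunobu alkylation. Displacement at the alkoxyphosphonium ion by the hindered, weakly acidic sulfonamide may be so slow that alkylation of the reduced azo reagent or SN2' attack leading to an allene takes over. The fallback separates activation from substitution; it sets out from 13 and 12 and comes back at 14. Mesylation of 13 (MsCl, Et3N, CH2Cl2, −20 °C) should give (2R)-but-3-yn-2-yl methanesulfonate F5, an isolable electrophile. The caesium salt of 12 (Cs2CO3, DMF, rt to 40 °C) should displace the mesylate of F5 by SN2 with inversion, giving 14 with the (S)-configured propargylic centre.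

3. Step 9, the bromodesilylation. Ring bromination of the electron-rich naphthalene may compete with bromination of the silver acetylide, and the bromodiyne may decompose when concentrated. The fallback replaces the silver acetylide by a lithium acetylide at low temperature; it sets out from 16 and comes back at 18. Desilylation of 16 with Bu4NF buffered with AcOH (THF, 0 °C) should give N-[(2S)-hexa-3,5-diyn-2-yl]-N-[(2S)-5-(4,5-dimethoxy-2-methylnaphthalen-1-yl)pent-4-yn-2-yl]-4-methylbenzenesulfonamide F6. Deprotonation of the terminal diyne of F6 with LiN(SiMe3)2 (THF, −78 °C) and quenching with NBS at −78 °C, where arene bromination does not occur, should give 18, which is carried into step 10 as a solution without being taken to dryness.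

Further compounds

F1 | step 10 | N-[(2S)-1-(3,5-dimethoxyphenyl)propan-2-yl]-4-methylbenzenesulfonamide | COc1cc(C[C@H](C)NS(=O)(=O)c2ccc(C)cc2)cc(OC)c1
F2 | step 10 | (1S,3S)-6,8-dimethoxy-1,3-dimethyl-2-(4-methylbenzenesulfonyl)-1,2,3,4-tetrahydroisoquinoline | COc1cc(OC)c2c(c1)C[C@H](C)N(S(=O)(=O)c1ccc(C)cc1)[C@H]2C
F3 | step 10 | (1S,3S)-5-bromo-6,8-dimethoxy-1,3-dimethyl-2-(4-methylbenzenesulfonyl)-1,2,3,4-tetrahydroisoquinoline | COc1cc(OC)c2c(c1Br)C[C@H](C)N(S(=O)(=O)c1ccc(C)cc1)[C@H]2C
F4 | step 10 | (4,5-dimethoxy-2-methylnaphthalen-1-yl)boronic acid | COc1cc(C)c(B(O)O)c2cccc(OC)c12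
F5 | step 7 | (2R)-but-3-yn-2-yl methanesulfonate | C[C@@H](OS(C)(=O)=O)C#C
F6 | step 9 | N-[(2S)-hexa-3,5-diyn-2-yl]-N-[(2S)-5-(4,5-dimethoxy-2-methylnaphthalen-1-yl)pent-4-yn-2-yl]-4-methylbenzenesulfonamide | C#CC#C[C@H](C)N(S(=O)(=O)c1ccc(C)cc1)[C@@H](C)CC#Cc1c(C)cc(OC)c2c(OC)cccc12
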